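## Structural features

The target is a 3,3,5,5-tetrasubstituted 1,2-dioxolane (O1–O2–C3–C4–C5). C3 carries a methyl group and the CH2CO2H arm (C2, C1), C5 carries a methyl group and the C6–C17 chain, and C4 is a bare CH2. The two ring methyls are cis, (3R,5R). From C5 the chain runs through C6H2 to two methyl-bearing stereocentres, C7 (S) and C9 (R), which are separated by C8H2 and anti to each other, and then through eight CH2 groups (C10–C17) to a phenyl ring. C3, C5, C7 and C9 therefore form a 1,3-alternating array with one CH2 between each pair and no heteroatom outside the ring to relay stereochemical information. The O–O bond is the fragile element (reductants, phosphines, low-valent metals, strong Lewis acids, heat), and the β-peroxy acid can open by elimination under strong base; because C3 and C5 bear no hydrogen, Kornblum–DeLaMare fragmentation is excluded. The real difficulty is to make two fully substituted peroxide C–O bonds with defined relative configuration when the groups on each carbon (CH3 against CH2R) hardly differ, and to relate that ring to the chain. The key step uses the fact that C3 and C5 are bridged by the single carbon C4: C3–C4–C5 maps onto a cyclopropane whose C3–C5 σ bond is exchanged for O1–O2, with a vinyl group on C3 as the latent C2–C1 acid arm.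

## Logic of the disconnections

21 ⇒ 20. No skeletal bond is cut; C1 is taken back from CO2H to CH2OH. The free β-peroxy acid is the most polar and base-sensitive compound of the route and is therefore made last. The forward step needs an oxidant that stops at the acid, works near neutral pH and leaves O–O alone.

20 ⇒ 18. The C1–O bond is removed (loss of water across C1=C2). A terminal alkene is an inert placeholder for the two-carbon arm and survives radicals and oxygen. The forward step needs anti-Markovnikov hydration by a reagent that does not reduce the peroxide, and it is the stage at which ring diastereomers are separated.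

18 ⇒ 16 + 17. O1–C5 and O2–C3 are cut. This removes the ring, both peroxide C–O bonds and both ring stereocentres at once and leaves a hydrocarbon and 17. The forward step must open the three-membered ring toward C5, capture 17 and close 5-exo. It offers no stereocontrol, which is accepted and answered by separation.

16 ⇒ 15 ⇒ 14. C1=C2 is cut (methylenation) and C2 is returned to the CH2OH level. The hydroxyl group is needed anyway to direct the cyclopropanation, so the vinyl group costs only two routine steps. C3 is quaternary, so nothing can epimerise, and the ring configuration does not matter.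

14 ⇒ 12 + 13. C3–C4 and C4–C5 are cut; C4 is a CH2 unit added across C3=C5. The gain is an acyclic allylic alcohol. The forward step must overcome the low reactivity of a tetrasubstituted alkene, which hydroxyl-directed delivery does, for both alkene isomers.

12 ⇒ 11 ⇒ 9 + 10. C3=C5 is cut after adjusting C2 to the ester level. This joins the three-carbon unit (C2, C3, C3-methyl) of 10 to a simple chain methyl ketone. The forward olefination is between an enolisable ketone and an α-branched phosphonate and is slow, but its geometry is irrelevant.

9 ⇒ 7. The C5–CH3 bond is cut, returning to the carboxylic acid that the next disconnection delivers directly. The forward step must stop at the ketone.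

7 ⇒ 4 + 5. C7–C8 is cut. C5, C6, C7 and the C7 methyl are bought in 5 as a stereocentre of known configuration, transferred by SN2 with inversion. The forward step must attack the alkyl C–O carbon of 5 and not its carbonyl.

4 ⇒ 1 + 2. C10–C11 is cut. C8, C9, C10 and the C9 methyl are bought in 2, whose two halogens differ enough in reactivity that the first coupling leaves the chloride as the handle for the next organometallic. The forward step needs Br-over-Cl chemoselectivity.

## Other disconnections considered

Alternative 1: The key-step product is 2-[(2R,4R)-2,4-dimethyl-12-phenyldodecyl]-4,4,5,5-tetramethyl-1,3,2-dioxaborolane A1. The cut removes C9–C10, C8–C9, C7–C8 and C6–C7 and leaves the ring untouched.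
- Forward step: 4,4,5,5-tetramethyl-2-(8-phenyloctyl)-1,3,2-dioxaborolane A2 is homologated four times, alternating a diamine-complexed, methyl-bearing α-lithiated ester carbenoid (C9, then C7) with a halomethyl carbenoid (C8, then C6).
- In favour: each stereocentre is set by reagent control through a stereospecific 1,2-migration, and the sequence can in principle run without purifying intermediates.
- Against: A1 ends at C6–B and lacks C5; a further coupling at boron with a 2-propenyl unit and an oxidative cleavage would be needed to reach 9. Every homologation is cryogenic and stoichiometric in chiral diamine. Nothing is contributed to the dioxolane.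
- Comparison, structure: it is the equal of the chosen chain synthesis in stereochemical purity and the better one in flexibility, since any C7/C9 isomer is available by changing the diamine enantiomer, which would be useful for reference samples.
- Comparison, mechanism: stereospecific boronate migration and SN2 inversion of a bought stereocentre are equally well defined.
- Comparison, step economy: the chosen plan reaches 9 in three steps, A2 to 9 needs about twice as many operations, and the same ring-forming step and separation would still follow.

Alternative 2: The key-step product is tert-butyl{2-[(3S,5R)-5-[(2S,4R)-2,4-dimethyl-12-phenyldodecyl]-3,5-dimethyl-1,2-dioxolan-3-yl]ethoxy}diphenylsilane A3. The cut is C4–C5 and O2–C3.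
- Forward step: 9 is converted into its silylperoxy ketal, SnCl4 ionises it to a peroxycarbenium ion at C5, tert-butyl[(3-methylbut-3-en-1-yl)oxy]diphenylsilane A4 adds through its CH2 terminus, and the silylated peroxide oxygen traps the tertiary C3 cation. Fluoride then gives 20.
- In favour: it starts from 9 and skips the five steps that build 16, and C1 already carries oxygen, so no borane is used next to the peroxide. On step economy it is the better plan by about two steps.
- Against: a strong Lewis acid acts on a peroxide. The peroxycarbenium ion can lose a C6 proton or rearrange with O–O cleavage, and the C3 cation can eliminate to allylic peroxides. The peroxy ketal needs ozone or concentrated H2O2.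
- Comparison, structure: it is the equal of the chosen plan, neither better nor worse, because the two quaternary centres are formed with the same CH3/CH2R ambiguity and the same four isomers are expected.
- Comparison, mechanism: the neutral radical chain tolerates every group present, whereas the cationic path has more exits. For that reason the radical route is kept as the main line and this one is used as its fallback.

Alternative 3: The key-step product is methyl 2-[(3R,5R)-5-[(2S,4R)-2,4-dimethyl-12-phenyldodecyl]-3,5-dimethyl-1,2-dioxolan-3-yl]acetate A5. The cut is C3–C4 and O1–C5.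
- Forward step: 9 is methylenated to (4S,6R)-2,4,6-trimethyl-14-phenyltetradec-1-ene A6. SnCl4 ionises methyl 3-methoxy-3-[(triethylsilyl)peroxy]butanoate A7, A6 adds to form C3–C4, and the peroxide oxygen captures the C5 cation. Saponification of A5 gives 21.
- In favour: the acid oxidation level is present from the start and three steps lead from 9 to 21. On step economy it is clearly the best of all plans.
- Against: the peroxycarbenium ion sits next to CH2CO2Me, is inductively destabilised and can lose the acidic C2 proton to give a peroxy crotonate instead of adding to A6. The C5 cation is a plain tertiary alkyl cation flanked by C4H2 and C6H2 and can eliminate. The final hydrolysis exposes a β-peroxy ester to base (ring opening by elimination).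
- Comparison: stereocontrol is equal (none), step count is better, and mechanistic security is lower than that of the radical route, whose C5 intermediate is a radical that only has to meet O2.

Key step: step 9

Assumption: 1, 2 and 5 are bought, 2 and 5 in high enantiomeric purity, so the chain enters the ring-forming step as one stereoisomer.

Remark on descriptors: the arrangement in space at C3 is the same from 18 to 21. Its label is R in 18 and 21 and S in 19 and 20, because CH2CH2B and CH2CH2OH rank below the ring CH2. Locants C1–C17 are those of the target throughout.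

## Route

Step 1
Reactants: 1 (7-bromoheptyl)benzene; 2 (2S)-1-bromo-3-chloro-2-methylpropane
Product: 4 [(9R)-10-chloro-9-methyldecyl]benzene, via (7-phenylheptyl)magnesium bromide 3 (not isolated)
Conditions: Mg, THF, 45 °C; then 2 (0.85 equiv), Li2CuCl4 (3 mol%), THF, −10 → 0 °C
Reagents that add atoms: none
Why: Copper-catalysed sp3–sp3 cross-coupling of a primary alkyl Grignard reagent with a primary alkyl bromide forms C10–C11; C–Br reacts much faster than C–Cl, so the chloride is kept. The C9 stereocentre of 2 is not a reacting centre, and its label changes from S to R only because CH2Br becomes a lower-ranking alkyl chain.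

Step 2
Reactants: 4 [(9R)-10-chloro-9-methyldecyl]benzene; 5 (4S)-4-methyloxetan-2-one
Product: 7 (3S,5R)-3,5-dimethyl-13-phenyltridecanoic acid, via [(2R)-2-methyl-10-phenyldecyl]magnesium chloride 6 (not isolated)
Conditions: Mg, BrCH2CH2Br (cat.), THF, 65 °C; CuBr·SMe2 (5 mol%), then 5, THF/Me2S, −30 → 0 °C; aq. HCl
Reagents that add atoms: none
Why: Copper-catalysed SN2 ring opening of a β-lactone by a Grignard reagent at the alkyl C–O carbon (C4 of 5) forms C7–C8 and releases the carboxylate. Inversion at that carbon converts the S centre of 5 into C7 with the S configuration required, and C9 is untouched.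

Step 3
Reactants: 7 (3S,5R)-3,5-dimethyl-13-phenyltridecanoic acid
Product: 9 (4S,6R)-4,6-dimethyl-14-phenyltetradecan-2-one, via dilithium gem-diolate 8 (not isolated)
Conditions: MeLi (2.3 equiv), THF, 0 °C → rt; inverse quench into cold 1 M HCl
Reagents that add atoms: methyllithium, [Li]C
Why: Methyl ketone synthesis from a carboxylic acid with two equivalents of an organolithium reagent; the dianionic adduct 8 cannot collapse before the quench, so a third addition is avoided. C7 is β to the new carbonyl and cannot epimerise.

Step 4
Reactants: 9 (4S,6R)-4,6-dimethyl-14-phenyltetradecan-2-one; 10 triethyl 2-phosphonopropionate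
Product: 11 ethyl (5S,7R)-2,3,5,7-tetramethyl-15-phenylpentadec-2-enoate (E/Z mixture)
Conditions: NaH, 10 (2 equiv), DME, 80 °C
Reagents that add atoms: none
Why: Horner–Wadsworth–Emmons olefination of a ketone with an α-methyl phosphonate forms C3=C5; it is slow and is driven by excess reagent and heat. Both alkene isomers are used, since the geometry is erased in step 9.

Step 5
Reactants: 11 ethyl (5S,7R)-2,3,5,7-tetramethyl-15-phenylpentadec-2-enoate
Product: 12 (5S,7R)-2,3,5,7-tetramethyl-15-phenylpentadec-2-en-1-ol (E/Z mixture)
Conditions: i-Bu2AlH (2.5 equiv), CH2Cl2, −78 → 0 °C; aq. potassium sodium tartrate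
Reagents that add atoms: none
Why: 1,2-Reduction of an α,β-unsaturated ester to the allylic alcohol by a dialkylaluminium hydride; the tetrasubstituted alkene and the arene are inert.

Step 6
Reactants: 12 (5S,7R)-2,3,5,7-tetramethyl-15-phenylpentadec-2-en-1-ol; 13 diiodomethane
Product: 14 {2-[(2S,4R)-2,4-dimethyl-12-phenyldodecyl]-1,2-dimethylcyclopropyl}methanol (mixture of ring diastereomers)
Conditions: Et2Zn (3 equiv), 13 (3.3 equiv), CH2Cl2, 0 °C → rt
Reagents that add atoms: none
Why: Simmons–Smith cyclopropanation in the Furukawa modification; coordination of the zinc carbenoid to the allylic oxygen delivers CH2 (C4) intramolecularly to the electron-rich tetrasubstituted alkene, forming C3–C4 and C4–C5. The ring stereocentres are not controlled and need not be.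

Step 7
Reactants: 14 {2-[(2S,4R)-2,4-dimethyl-12-phenyldodecyl]-1,2-dimethylcyclopropyl}methanol
Product: 15 2-[(2S,4R)-2,4-dimethyl-12-phenyldodecyl]-1,2-dimethylcyclopropane-1-carbaldehyde
Conditions: TEMPO (10 mol%), PhI(OAc)2 (1.2 equiv), CH2Cl2, rt
Reagents that add atoms: none
Why: Nitroxyl-catalysed oxidation of a primary alcohol stops at the aldehyde under anhydrous conditions. The aldehyde sits on a quaternary carbon and has no α-hydrogen to lose.

Step 8
Reactants: 15 2-[(2S,4R)-2,4-dimethyl-12-phenyldodecyl]-1,2-dimethylcyclopropane-1-carbaldehyde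
Product: 16 1-[(2S,4R)-2,4-dimethyl-12-phenyldodecyl]-2-ethenyl-1,2-dimethylcyclopropane (mixture of ring diastereomers)
Conditions: Ph3PCH3Br (1.5 equiv), KOt-Bu (1.4 equiv), THF, 0 °C → rt
Reagents that add atoms: methyltriphenylphosphonium bromide, C[P+](c1ccccc1)(c1ccccc1)c1ccccc1.[Br-]
Why: Wittig methylenation with the unstabilised ylide adds C1; non-enolisable α-quaternary aldehydes are good substrates.

Step 9
Reactants: 16 1-[(2S,4R)-2,4-dimethyl-12-phenyldodecyl]-2-ethenyl-1,2-dimethylcyclopropane; 17 dioxygen
Product: 18 (3R,5R)-3-ethenyl-5-[(2S,4R)-2,4-dimethyl-12-phenyldodecyl]-3,5-dimethyl-1,2-dioxolane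
Conditions: PhSSPh (0.2 equiv), AIBN (0.1 equiv), O2 (1 atm), hν (visible lamp, Pyrex), MeCN/PhCF3, 0 °C; small scale, behind a shield
Reagents that add atoms: none
Why: Light cleaves PhSSPh to PhS radicals (AIBN sustains the chain), one of which adds reversibly to C1 of the vinyl group of 16; the cyclopropylcarbinyl radical at C2 then breaks the C3–C5 bond, because this puts the spin on tertiary C5 and not on primary C4, and leaves a C2=C3 allyl sulfide. Triplet 17 combines with the C5 radical to form C5–O1, the peroxyl radical attacks C3 to form O2–C3, and loss of the PhS radical from the β-thio radical at C2 restores the vinyl group and returns the chain carrier, so both ring oxygens come from 17 and the disulfide is substoichiometric. The closest known reaction type is the thiyl- or selenyl-radical-catalysed [3+2] oxygenation of vinylcyclopropanes to 3-vinyl-1,2-dioxolanes, applied here with both ring termini fully substituted. The dioxolane, the only ring formed, closes in the 5-exo-trig mode by an oxygen radical on alkene carbon C3. C5 is fixed when 17 adds to one face of the planar radical, under weak 1,3-induction from C7 only; C3 is fixed relative to C5 in the envelope-like transition state of the closure, where CH3 and CH2R on C5, and CH3 and the allyl sulfide arm on C3, differ too little to bias it. For that reason the ring configuration of 16 is irrelevant and no diastereocontrol is claimed: 18 is expected together with its (3S,5S), (3R,5S) and (3S,5R) ring isomers, which are carried on and removed after step 10. What the step needs is regioselective ring opening (secured by the tertiary against primary radical), fast capture of 17 (secured by saturation at 0 °C) and 5-exo closure ahead of hydrogen abstraction or 6-endo attack at C2 (favoured because only the 5-exo adduct has the fast C–S scission as exit).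

Step 10
Reactants: 18 (3R,5R)-3-ethenyl-5-[(2S,4R)-2,4-dimethyl-12-phenyldodecyl]-3,5-dimethyl-1,2-dioxolane
Product: 20 2-[(3S,5R)-5-[(2S,4R)-2,4-dimethyl-12-phenyldodecyl]-3,5-dimethyl-1,2-dioxolan-3-yl]ethan-1-ol, via B-alkyl-9-BBN adduct 19 (not isolated)
Conditions: 9-BBN (2.5 equiv), THF, 0 °C → rt, under argon; then NaBO3·4H2O, THF/H2O, rt; SiO2 chromatography, then preparative HPLC
Reagents that add atoms: sodium perborate (NaBO3·4H2O), [Na+].[O-]OB=O
Why: Hydroboration–oxidation; the hindered dialkylborane places boron on terminal C1, three bonds from the peroxide oxygen, and perborate oxidises C–B at mild pH. Dialkyl peroxides without α-hydrogen are not expected to react with a dialkylborane or with perborate at room temperature. The trans-dimethyl isomers should separate from the cis pair on silica at this more polar stage; the two cis isomers are resolved by HPLC and assigned by NOE (cis/trans) and by crystallography of a heavy-atom ester.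

Step 11
Reactants: 20 2-[(3S,5R)-5-[(2S,4R)-2,4-dimethyl-12-phenyldodecyl]-3,5-dimethyl-1,2-dioxolan-3-yl]ethan-1-ol
Product: 21 2-[(3R,5R)-5-[(2S,4R)-2,4-dimethyl-12-phenyldodecyl]-3,5-dimethyl-1,2-dioxolan-3-yl]acetic acid
Conditions: TEMPO (20 mol%), PhI(OAc)2 (2.4 equiv), MeCN/H2O (1:1), rt
Reagents that add atoms: water, O
Why: Nitroxyl-catalysed oxidation of a primary alcohol in aqueous medium proceeds through the aldehyde hydrate to the carboxylic acid. The conditions are near neutral, metal-free and non-reducing, so the O–O bond and the β-peroxy acid are not at risk.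

## Compound list

1 | (7-bromoheptyl)benzene | BrCCCCCCCc1ccccc1 | starting material
2 | (2S)-1-bromo-3-chloro-2-methylpropane | C[C@H](CBr)CCl | starting material
3 | (7-phenylheptyl)magnesium bromide | Br[Mg]CCCCCCCc1ccccc1 | intermediate (not isolated)
4 | [(9R)-10-chloro-9-methyldecyl]benzene | C[C@H](CCCCCCCCc1ccccc1)CCl | intermediate
5 | (4S)-4-methyloxetan-2-one | C[C@H]1CC(=O)O1 | starting material
6 | [(2R)-2-methyl-10-phenyldecyl]magnesium chloride | C[C@H](CCCCCCCCc1ccccc1)C[Mg]Cl | intermediate (not isolated)
7 | (3S,5R)-3,5-dimethyl-13-phenyltridecanoic acid | C[C@H](CCCCCCCCc1ccccc1)C[C@H](C)CC(=O)O | intermediate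
8 | dilithium (4S,6R)-4,6-dimethyl-14-phenyltetradecane-2,2-diolate | C[C@H](CCCCCCCCc1ccccc1)C[C@H](C)CC(C)([O-])[O-].[Li+].[Li+] | intermediate (not isolated)
9 | (4S,6R)-4,6-dimethyl-14-phenyltetradecan-2-one | C[C@H](CCCCCCCCc1ccccc1)C[C@H](C)CC(C)=O | intermediate
10 | triethyl 2-phosphonopropionate (racemic) | CCOC(=O)C(C)P(=O)(OCC)OCC | starting material
11 | ethyl (5S,7R)-2,3,5,7-tetramethyl-15-phenylpentadec-2-enoate (E/Z mixture) | C[C@H](CCCCCCCCc1ccccc1)C[C@H](C)CC(C)=C(C)C(=O)OCC | intermediate
12 | (5S,7R)-2,3,5,7-tetramethyl-15-phenylpentadec-2-en-1-ol (E/Z mixture) | C[C@H](CCCCCCCCc1ccccc1)C[C@H](C)CC(C)=C(C)CO | intermediate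
13 | diiodomethane | ICI | starting material
14 | {2-[(2S,4R)-2,4-dimethyl-12-phenyldodecyl]-1,2-dimethylcyclopropyl}methanol (ring diastereomers) | C[C@H](CCCCCCCCc1ccccc1)C[C@H](C)CC1(C)CC1(C)CO | intermediate
15 | 2-[(2S,4R)-2,4-dimethyl-12-phenyldodecyl]-1,2-dimethylcyclopropane-1-carbaldehyde (ring diastereomers) | C[C@H](CCCCCCCCc1ccccc1)C[C@H](C)CC1(C)CC1(C)C=O | intermediate
16 | 1-[(2S,4R)-2,4-dimethyl-12-phenyldodecyl]-2-ethenyl-1,2-dimethylcyclopropane (ring diastereomers) | C[C@H](CCCCCCCCc1ccccc1)C[C@H](C)CC1(C)CC1(C)C=C | intermediate
17 | dioxygen | O=O | starting material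
18 | (3R,5R)-3-ethenyl-5-[(2S,4R)-2,4-dimethyl-12-phenyldodecyl]-3,5-dimethyl-1,2-dioxolane | C[C@H](CCCCCCCCc1ccccc1)C[C@H](C)C[C@]1(C)C[C@](C)(C=C)OO1 | intermediate
19 | 9-{2-[(3S,5R)-5-[(2S,4R)-2,4-dimethyl-12-phenyldodecyl]-3,5-dimethyl-1,2-dioxolan-3-yl]ethyl}-9-borabicyclo[3.3.1]nonane | C[C@H](CCCCCCCCc1ccccc1)C[C@H](C)C[C@]1(C)C[C@](C)(CCB2C3CCCC2CCC3)OO1 | intermediate (not isolated)
20 | 2-[(3S,5R)-5-[(2S,4R)-2,4-dimethyl-12-phenyldodecyl]-3,5-dimethyl-1,2-dioxolan-3-yl]ethan-1-ol | C[C@H](CCCCCCCCc1ccccc1)C[C@H](C)C[C@]1(C)C[C@](C)(CCO)OO1 | intermediate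
21 | 2-[(3R,5R)-5-[(2S,4R)-2,4-dimethyl-12-phenyldodecyl]-3,5-dimethyl-1,2-dioxolan-3-yl]acetic acid | C[C@H](CCCCCCCCc1ccccc1)C[C@H](C)C[C@]1(C)C[C@](C)(CC(=O)O)OO1 | target

## Step count and least certain steps

Total: 11 steps. Longest linear sequence: 11 steps, from 1 to 21; all other building blocks are bought and used directly.

Step 9 (key step).
- What may go wrong: closure of the peroxyl radical onto the fully substituted C3 may be slow enough for hydrogen abstraction (open-chain allylic hydroperoxides) or 6-endo attack at C2 to take over. Facial selection at C5 and C3 is expected to be close to random, so the wanted isomer would be a minor part of a four-component mixture.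
- Fallback: this sets out from 9 and comes back at 20. Wittig methylenation of 9 gives (4S,6R)-2,4,6-trimethyl-14-phenyltetradec-1-ene F1 (the same compound as A6). Ozonolysis in CH2Cl2/MeOH at −78 °C traps the carbonyl oxide as (4S,6R)-2-hydroperoxy-2-methoxy-4,6-dimethyl-14-phenyltetradecane F2. Et3SiOTf and 2,6-lutidine convert it into triethyl{[(4S,6R)-2-methoxy-4,6-dimethyl-14-phenyltetradecan-2-yl]peroxy}silane F3. SnCl4 in CH2Cl2 at −78 °C ionises F3 in the presence of [(3-methylbut-3-en-1-yl)oxy]tri(propan-2-yl)silane F4 (from 3-methylbut-3-en-1-ol, i-Pr3SiCl and imidazole) and should give {2-[(3S,5R)-5-[(2S,4R)-2,4-dimethyl-12-phenyldodecyl]-3,5-dimethyl-1,2-dioxolan-3-yl]ethoxy}tri(propan-2-yl)silane F5 with its ring isomers. Bu4NF then releases 20.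
- Limits of the fallback: it avoids the vinylcyclopropane and the borane but does not cure the lack of stereocontrol.

Step 4.
- What may go wrong: enolisation of the methyl ketone by the phosphonate anion and slow addition of the α-branched reagent may leave the olefination incomplete, and base may shift the new double bond out of conjugation.
- Fallback: this sets out from 7 and comes back at 11. Activation of 7 with 1,1'-carbonyldiimidazole and acylation of the magnesium enolate of potassium ethyl 2-methylmalonate (MgCl2, Et3N), with loss of CO2, gives ethyl (5S,7R)-2,5,7-trimethyl-3-oxo-15-phenylpentadecanoate F6. NaH and ClP(O)(OEt)2 give ethyl (5S,7R)-3-[(diethoxyphosphoryl)oxy]-2,5,7-trimethyl-15-phenylpentadec-2-enoate F7. Me2CuLi in Et2O at −78 → −20 °C replaces the phosphate by methyl and delivers 11 as one alkene isomer. The alkene is then made by cross-coupling and not by carbonyl olefination.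

Step 10.
- What may go wrong: reductive cleavage of the O–O bond by the borane, or by alkyl radicals if traces of oxygen start borane autoxidation, would give 1,3-diols; incomplete resolution of the two cis isomers is the second concern.
- Fallback: this sets out from 18 and comes back at 21, without any borane. Ozonolysis of 18 (CH2Cl2, −78 °C; Me2S) gives (3R,5R)-5-[(2S,4R)-2,4-dimethyl-12-phenyldodecyl]-3,5-dimethyl-1,2-dioxolane-3-carbaldehyde F8. Wittig reaction with Ph3P=CHOMe gives (3R,5R)-5-[(2S,4R)-2,4-dimethyl-12-phenyldodecyl]-3-(2-methoxyethenyl)-3,5-dimethyl-1,2-dioxolane F9. Mild aqueous acid hydrolyses it to 2-[(3R,5R)-5-[(2S,4R)-2,4-dimethyl-12-phenyldodecyl]-3,5-dimethyl-1,2-dioxolan-3-yl]acetaldehyde F10. Pinnick oxidation (NaClO2, NaH2PO4, 2-methylbut-2-ene) gives 21.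

Step 2.
- What may go wrong: attack of the β-branched Grignard reagent at the lactone carbonyl, or base-induced elimination of 5 to crotonate, may compete with the SN2 opening.
- Fallback: this sets out from 4 (through 6) and comes back at 9. Formylation of 6 with N,N-dimethylformamide gives (3R)-3-methyl-11-phenylundecanal F11. Wittig reaction with 1-(triphenylphosphoranylidene)propan-2-one gives (3E,6R)-6-methyl-14-phenyltetradec-3-en-2-one F12. Copper-catalysed asymmetric conjugate addition of MeMgBr (CuBr·SMe2, Josiphos, t-BuOMe, −75 °C), with the ligand antipode that delivers methyl to the Si face of C4 of F12, gives 9 directly. The anti relationship would be checked through the shift pattern of the C8 methylene protons. C7 is then set by catalyst control and not from the chiral pool.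

## Further compounds

F1 | step 9 | (4S,6R)-2,4,6-trimethyl-14-phenyltetradec-1-ene | C[C@H](CCCCCCCCc1ccccc1)C[C@H](C)CC(C)=C
F2 | step 9 | (4S,6R)-2-hydroperoxy-2-methoxy-4,6-dimethyl-14-phenyltetradecane (C2 epimers) | C[C@H](CCCCCCCCc1ccccc1)C[C@H](C)CC(C)(OC)OO
F3 | step 9 | triethyl{[(4S,6R)-2-methoxy-4,6-dimethyl-14-phenyltetradecan-2-yl]peroxy}silane (C2 epimers) | C[C@H](CCCCCCCCc1ccccc1)C[C@H](C)CC(C)(OC)OO[Si](CC)(CC)CC
F4 | step 9 | [(3-methylbut-3-en-1-yl)oxy]tri(propan-2-yl)silane | C=C(C)CCO[Si](C(C)C)(C(C)C)C(C)C
F5 | step 9 | {2-[(3S,5R)-5-[(2S,4R)-2,4-dimethyl-12-phenyldodecyl]-3,5-dimethyl-1,2-dioxolan-3-yl]ethoxy}tri(propan-2-yl)silane | C[C@H](CCCCCCCCc1ccccc1)C[C@H](C)C[C@]1(C)C[C@](C)(CCO[Si](C(C)C)(C(C)C)C(C)C)OO1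
F6 | step 4 | ethyl (5S,7R)-2,5,7-trimethyl-3-oxo-15-phenylpentadecanoate (C2 epimers) | C[C@H](CCCCCCCCc1ccccc1)C[C@H](C)CC(=O)C(C)C(=O)OCC
F7 | step 4 | ethyl (5S,7R)-3-[(diethoxyphosphoryl)oxy]-2,5,7-trimethyl-15-phenylpentadec-2-enoate | C[C@H](CCCCCCCCc1ccccc1)C[C@H](C)CC(OP(=O)(OCC)OCC)=C(C)C(=O)OCC
F8 | step 10 | (3R,5R)-5-[(2S,4R)-2,4-dimethyl-12-phenyldodecyl]-3,5-dimethyl-1,2-dioxolane-3-carbaldehyde | C[C@H](CCCCCCCCc1ccccc1)C[C@H](C)C[C@]1(C)C[C@](C)(C=O)OO1
F9 | step 10 | (3R,5R)-5-[(2S,4R)-2,4-dimethyl-12-phenyldodecyl]-3-(2-methoxyethenyl)-3,5-dimethyl-1,2-dioxolane (E/Z mixture) | C[C@H](CCCCCCCCc1ccccc1)C[C@H](C)C[C@]1(C)C[C@](C)(C=COC)OO1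
F10 | step 10 | 2-[(3R,5R)-5-[(2S,4R)-2,4-dimethyl-12-phenyldodecyl]-3,5-dimethyl-1,2-dioxolan-3-yl]acetaldehyde | C[C@H](CCCCCCCCc1ccccc1)C[C@H](C)C[C@]1(C)C[C@](C)(CC=O)OO1
F11 | step 2 | (3R)-3-methyl-11-phenylundecanal | C[C@H](CCCCCCCCc1ccccc1)CC=O
F12 | step 2 | (3E,6R)-6-methyl-14-phenyltetradec-3-en-2-one | C[C@H](CCCCCCCCc1ccccc1)C/C=C/C(C)=O
A1 | alternative 1 | 2-[(2R,4R)-2,4-dimethyl-12-phenyldodecyl]-4,4,5,5-tetramethyl-1,3,2-dioxaborolane | C[C@H](CCCCCCCCc1ccccc1)C[C@H](C)CB1OC(C)(C)C(C)(C)O1
A2 | alternative 1 | 4,4,5,5-tetramethyl-2-(8-phenyloctyl)-1,3,2-dioxaborolane | CC1(C)OB(CCCCCCCCc2ccccc2)OC1(C)C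
A3 | alternative 2 | tert-butyl{2-[(3S,5R)-5-[(2S,4R)-2,4-dimethyl-12-phenyldodecyl]-3,5-dimethyl-1,2-dioxolan-3-yl]ethoxy}diphenylsilane | C[C@H](CCCCCCCCc1ccccc1)C[C@H](C)C[C@]1(C)C[C@](C)(CCO[Si](c2ccccc2)(c2ccccc2)C(C)(C)C)OO1
A4 | alternative 2 | tert-butyl[(3-methylbut-3-en-1-yl)oxy]diphenylsilane | C=C(C)CCO[Si](c1ccccc1)(c1ccccc1)C(C)(C)C
A5 | alternative 3 | methyl 2-[(3R,5R)-5-[(2S,4R)-2,4-dimethyl-12-phenyldodecyl]-3,5-dimethyl-1,2-dioxolan-3-yl]acetate | C[C@H](CCCCCCCCc1ccccc1)C[C@H](C)C[C@]1(C)C[C@](C)(CC(=O)OC)OO1
A6 | alternative 3 | (4S,6R)-2,4,6-trimethyl-14-phenyltetradec-1-ene | C[C@H](CCCCCCCCc1ccccc1)C[C@H](C)CC(C)=C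
A7 | alternative 3 | methyl 3-methoxy-3-[(triethylsilyl)peroxy]butanoate | COC(=O)CC(C)(OC)OO[Si](CC)(CC)CC
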